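In the furo[3,4-c]furan-1-one core (C-1 carbonyl, O-2, C-3, C-3a, C-4, O-5, C-6, C-6a) all four methine hydrogens lie on one face. The tetrahydrofuran ring can therefore be carried as a flat furan, with C-3 as the only stereocentre. Its C-4–O-5–C-6 triad maps onto C-5–O-1–C-2 of a 2-aryl-4-methyloxazole. Heating this oxazole with an enantioenriched γ-aryl-γ-hydroxy ynoate forms C-3a–C-4 and C-6–C-6a in one Diels–Alder event. Acetonitrile leaves, the furan appears, and the hydroxy ester closes to the lactone. Hydrogenation from the face opposite the C-3 aryl group then sets C-3a, C-6 and C-6a.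

Key step: step 5

Assumption: the (S)-BINOL–titanium alkynylzinc system is taken to attack the Si face of aryl aldehydes, as it does in dialkylzinc additions. If the sense were opposite, (R)-BINOL would be used in step 2 and nothing else would change.

Step 1
Reactants: 1 syringaldehyde (4-hydroxy-3,5-dimethoxybenzaldehyde)
Product: 2 4-(tert-butyldimethylsilyloxy)-3,5-dimethoxybenzaldehyde
Conditions: TBSCl, imidazole, DMF, rt
Reagents that add atoms: tert-butyldimethylsilyl chloride, CC(C)(C)[Si](C)(C)Cl
Why: Imidazole-promoted O-silylation of a phenol; the silyl ether removes the acidic proton before the organozinc step, withstands neutral thermolysis and hydrogenation, and no stereocentre is involved.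

Step 2
Reactants: 2 4-(tert-butyldimethylsilyloxy)-3,5-dimethoxybenzaldehyde; 3 methyl propiolate
Product: 5 methyl (R)-4-[4-(tert-butyldimethylsilyloxy)-3,5-dimethoxyphenyl]-4-hydroxybut-2-ynoate, via alkynylzinc reagent 4 (not isolated)
Conditions: (S)-BINOL (40 mol %), ZnEt2, HMPA, CH2Cl2, rt; Ti(OiPr)4; then 2, rt; H2O quench
Reagents that add atoms: diethylzinc, CC[Zn]CC (zinc and one ethyl group stay only in intermediate 4)
Why: Catalytic asymmetric alkynylation of an aldehyde (alkynylzinc addition under BINOL–titanium control): ZnEt2 zincates the terminal alkyne to 4, and the (S)-BINOL-bound titanium centre that activates aldehyde 2 leaves only its Si face open, which sets the carbinol carbon (the later C-3) as R.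

Step 3
Reactants: 6 4-bromocatechol (4-bromobenzene-1,2-diol)
Product: 7 4-bromo-1,2-bis(tert-butyldimethylsilyloxy)benzene
Conditions: TBSCl (2.2 equiv), imidazole, DMF, rt
Reagents that add atoms: tert-butyldimethylsilyl chloride, CC(C)(C)[Si](C)(C)Cl
Why: Double O-silylation of the catechol under the same imidazole catalysis, needed because free phenols would quench the organometals of step 4; no stereocentre is involved.

Step 4
Reactants: 8 4-methyloxazole; 7 4-bromo-1,2-bis(tert-butyldimethylsilyloxy)benzene
Product: 11 2-[3,4-bis(tert-butyldimethylsilyloxy)phenyl]-4-methyloxazole, via 2-lithio-4-methyloxazole 9 (not isolated), via oxazol-2-ylzinc chloride 10 (not isolated)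
Conditions: n-BuLi, THF, −78 °C; ZnCl2, −78 °C to rt; 7, Pd(PPh3)4 (5 mol %), THF, 65 °C
Reagents that add atoms: n-butyllithium, [Li]CCCC (lithium stays only in intermediate 9); zinc chloride, Cl[Zn]Cl (zinc and chlorine stay only in intermediate 10)
Why: Negishi coupling: n-BuLi removes the most acidic proton (C-2–H) of 8, transmetalation to zinc holds the 2-metalated oxazole in its ring-closed form, and palladium-catalysed cross-coupling with bromide 7 makes the aryl–C-2 bond without any base that could attack the aryl silyl ethers; no stereocentre is involved.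

Step 5
Reactants: 5 methyl (R)-4-[4-(tert-butyldimethylsilyloxy)-3,5-dimethoxyphenyl]-4-hydroxybut-2-ynoate; 11 2-[3,4-bis(tert-butyldimethylsilyloxy)phenyl]-4-methyloxazole
Product: 14 (3R)-6-[3,4-bis(tert-butyldimethylsilyloxy)phenyl]-3-[4-(tert-butyldimethylsilyloxy)-3,5-dimethoxyphenyl]-1H,3H-furo[3,4-c]furan-1-one, via oxa-azanorbornadiene adduct 12 (not isolated), via furan hydroxy ester 13 (not isolated)
Conditions: 11 (1.5 equiv), o-dichlorobenzene, 180 °C, argon sweep (MeCN and MeOH distil off)
Reagents that add atoms: none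
Why: The electron-rich oxazole 11 reacts as a 2-azadiene (oxazole C-5=C-4–N-3=C-2) with the electron-poor triple bond of 5 in a concerted, suprafacial, normal-demand [4+2] cycloaddition that makes the product bonds C-3a–C-4 and C-6–C-6a together and gives the 7-oxa-2-azanorbornadiene 12; cycloreversion expels acetonitrile (oxazole N-3, C-4 and its methyl group) and leaves furan 13, whose hydroxy ester closes at the same temperature to lactone 14 as methanol distils off. The closest known reaction type is the oxazole–alkyne Diels–Alder/retro-Diels–Alder synthesis of furans. The furan ring is closed by the cycloaddition (six-membered transition state, then loss of the two-atom nitrile bridge), and the lactone ring by a 5-exo-trig addition–elimination of the carbinol oxygen on the ester carbonyl. No new stereocentre is formed, and C-3 passes through unchanged because the medium holds neither acid nor base and the C-3–O bond is never broken. The step needs regioselectivity: the largest HOMO coefficient of 11 lies at oxazole C-5 (the 4-methyl and 2-aryl groups act as the para- and ortho-directing donors of the diene) and pairs with the β-carbon of the ynoate, which has the largest LUMO coefficient, and the same orientation puts the bulky carbinol carbon next to the unsubstituted C-5–H and not next to the aryl group. It also needs chemoselectivity for the ynoate, which the arenes and silyl ethers grant because they are inert to neutral thermolysis.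

Step 6
Reactants: 14 (3R)-6-[3,4-bis(tert-butyldimethylsilyloxy)phenyl]-3-[4-(tert-butyldimethylsilyloxy)-3,5-dimethoxyphenyl]-1H,3H-furo[3,4-c]furan-1-one
Product: 15 (3S,3aS,6S,6aR)-6-[3,4-bis(tert-butyldimethylsilyloxy)phenyl]-3-[4-(tert-butyldimethylsilyloxy)-3,5-dimethoxyphenyl]tetrahydro-1H,3H-furo[3,4-c]furan-1-one
Conditions: H2 (50 bar), 5% Rh/Al2O3, EtOAc, 25 °C
Reagents that add atoms: none
Why: Heterogeneous syn-hydrogenation of a furan to the cis-tetrahydrofuran over rhodium, a metal of low hydrogenolysis activity toward benzylic C–O bonds: the flat, strained bicycle meets the surface by the face that carries H-3 because the C-3 aryl group blocks the other, so H-3a, H-6a and H-6 all arrive cis to H-3, an outcome reinforced by the need for a cis ring fusion and by suprafacial addition across C-6=C-6a (C-3 is spatially unchanged, its descriptor turns from R to S only through the new ligand ranking).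

Step 7
Reactants: 15 (3S,3aS,6S,6aR)-tris(silyl ether) of the target
Product: 16 (3S,3aS,6S,6aR)-6-(3,4-dihydroxyphenyl)-3-(4-hydroxy-3,5-dimethoxyphenyl)tetrahydro-1H,3H-furo[3,4-c]furan-1-one (CNP0224550.1)
Conditions: TBAF, AcOH (1:1), THF, 0 °C, argon
Reagents that add atoms: none
Why: Fluoride-induced cleavage of the three aryl silyl ethers, with acetic acid protonating each phenoxide as it forms so that neither para-quinone methide formation (epimerisation at C-3 or C-6) nor lactone opening can start; all four stereocentres stay untouched.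

Compound list
1 | syringaldehyde | COc1cc(C=O)cc(OC)c1O | starting material
2 | 4-(tert-butyldimethylsilyloxy)-3,5-dimethoxybenzaldehyde | COc1cc(C=O)cc(OC)c1O[Si](C)(C)C(C)(C)C | intermediate
3 | methyl propiolate | C#CC(=O)OC | starting material
4 | ethyl(3-methoxy-3-oxoprop-1-yn-1-yl)zinc | CC[Zn]C#CC(=O)OC | intermediate
5 | methyl (R)-4-[4-(tert-butyldimethylsilyloxy)-3,5-dimethoxyphenyl]-4-hydroxybut-2-ynoate | COC(=O)C#C[C@H](O)c1cc(OC)c(O[Si](C)(C)C(C)(C)C)c(OC)c1 | intermediate
6 | 4-bromobenzene-1,2-diol | Oc1ccc(Br)cc1O | starting material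
7 | 4-bromo-1,2-bis(tert-butyldimethylsilyloxy)benzene | CC(C)(C)[Si](C)(C)Oc1ccc(Br)cc1O[Si](C)(C)C(C)(C)C | intermediate
8 | 4-methyloxazole | Cc1cocn1 | starting material
9 | 2-lithio-4-methyloxazole | Cc1coc([Li])n1 | intermediate
10 | (4-methyloxazol-2-yl)zinc chloride | Cc1coc([Zn]Cl)n1 | intermediate
11 | 2-[3,4-bis(tert-butyldimethylsilyloxy)phenyl]-4-methyloxazole | Cc1coc(-c2ccc(O[Si](C)(C)C(C)(C)C)c(O[Si](C)(C)C(C)(C)C)c2)n1 | intermediate
12 | methyl 1-aryl-3-methyl-5-[(R)-aryl(hydroxy)methyl]-7-oxa-2-azabicyclo[2.2.1]hepta-2,5-diene-6-carboxylate (both bridgehead diastereomers) | COC(=O)C1=C([C@H](O)c2cc(OC)c(O[Si](C)(C)C(C)(C)C)c(OC)c2)C2OC1(c1ccc(O[Si](C)(C)C(C)(C)C)c(O[Si](C)(C)C(C)(C)C)c1)N=C2C | intermediate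
13 | methyl 2-[3,4-bis(tert-butyldimethylsilyloxy)phenyl]-4-{(R)-[4-(tert-butyldimethylsilyloxy)-3,5-dimethoxyphenyl](hydroxy)methyl}furan-3-carboxylate | COC(=O)c1c([C@H](O)c2cc(OC)c(O[Si](C)(C)C(C)(C)C)c(OC)c2)coc1-c1ccc(O[Si](C)(C)C(C)(C)C)c(O[Si](C)(C)C(C)(C)C)c1 | intermediate
14 | (3R)-6-[3,4-bis(tert-butyldimethylsilyloxy)phenyl]-3-[4-(tert-butyldimethylsilyloxy)-3,5-dimethoxyphenyl]-1H,3H-furo[3,4-c]furan-1-one | COc1cc([C@H]2OC(=O)c3c2coc3-c2ccc(O[Si](C)(C)C(C)(C)C)c(O[Si](C)(C)C(C)(C)C)c2)cc(OC)c1O[Si](C)(C)C(C)(C)C | intermediate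
15 | (3S,3aS,6S,6aR)-tris(tert-butyldimethylsilyl) ether of the target | COc1cc([C@H]2OC(=O)[C@@H]3[C@H]2CO[C@@H]3c2ccc(O[Si](C)(C)C(C)(C)C)c(O[Si](C)(C)C(C)(C)C)c2)cc(OC)c1O[Si](C)(C)C(C)(C)C | intermediate
16 | (3S,3aS,6S,6aR)-6-(3,4-dihydroxyphenyl)-3-(4-hydroxy-3,5-dimethoxyphenyl)tetrahydro-1H,3H-furo[3,4-c]furan-1-one | COc1cc([C@H]2OC(=O)[C@@H]3[C@H]2CO[C@@H]3c2ccc(O)c(O)c2)cc(OC)c1O | target

Total step count: 7. Longest linear sequence: 5 steps (1, 2, 5, 6, 7; the branch 3, 4, 5, 6, 7 is equally long).

Steps most likely to fail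

Step 5. The intermolecular cycloaddition of a 2-aryl oxazole with an internal, singly activated alkyne may be too slow. At the temperature needed the propargylic alcohol may start to decay, and the orientation may be incompletely controlled.
- The fallback is a temporary silicon connection. It sets out from 11 and 5 and returns at 14.
- Oxazole 11 is deprotonated at its free C-5 position (n-BuLi, THF, −78 °C) to the 5-lithio-oxazole F1. This is quenched with iPr2SiCl2 to the chlorosilane F2.
- Addition of 5 and imidazole gives the diisopropylsilyl ether F3, in which diene terminus and alkyne are joined by a three-atom Si–O–C tether.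
- The now intramolecular Diels–Alder reaction (toluene, 140 °C, sealed tube) can only bond oxazole C-5 to the carbinol-bearing alkyne carbon. The bridged adduct F4 loses acetonitrile to the oxasilole-fused furan F5.
- TBAF/AcOH cleaves the Si–O bond, the furyl–Si bond and the aryl silyl ethers, and the hydroxy ester lactonises to the triphenol lactone F6. TBSCl/imidazole then returns 14.

Step 6. Three things may go wrong: hydrogenolysis of the doubly activated C-3–O bond, saturation of an arene, or stalling after the first equivalent of hydrogen at the push–pull enol ether stage.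
- The fallback splits the reduction into two mechanistically different halves. It sets out from 14 and returns at 15.
- Hydrogenation at 1 bar over Rh/Al2O3 is stopped after one equivalent at the 3a,4-dihydro lactone F7. H-3a is delivered anti to the C-3 aryl group.
- The remaining C-6=C-6a bond is then reduced by ionic hydrogenation (Et3SiH, CF3CO2H, CH2Cl2, −20 °C).
- Protonation at C-6a can only give the cis-fused bicycle. Hydride then attacks the aryl-stabilised oxocarbenium ion at C-6 from the convex face, which again places H-6 cis to the other three hydrogens.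

Step 4. The 2-metalated oxazole may open to the isocyano enolate before transmetalation, and oxidative addition of the electron-rich bromide may be slow.
- The fallback dispenses with the organometal. It sets out from 7 and 8 and returns at 11.
- It is a direct C-2–H arylation by concerted metalation–deprotonation (Pd(OAc)2, RuPhos, K2CO3, pivalic acid, toluene, 110 °C). The non-polar solvent favours C-2 over C-5.
- No new compound arises (F0).

Further compounds
F1 | step 5 | 2-[3,4-bis(tert-butyldimethylsilyloxy)phenyl]-5-lithio-4-methyloxazole | Cc1nc(-c2ccc(O[Si](C)(C)C(C)(C)C)c(O[Si](C)(C)C(C)(C)C)c2)oc1[Li]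
F2 | step 5 | 2-[3,4-bis(tert-butyldimethylsilyloxy)phenyl]-5-[chloro(diisopropyl)silyl]-4-methyloxazole | Cc1nc(-c2ccc(O[Si](C)(C)C(C)(C)C)c(O[Si](C)(C)C(C)(C)C)c2)oc1[Si](Cl)(C(C)C)C(C)C
F3 | step 5 | (R)-diisopropyl(oxazol-5-yl)silyl ether of 5 | COC(=O)C#C[C@H](O[Si](C(C)C)(C(C)C)c1oc(-c2ccc(O[Si](C)(C)C(C)(C)C)c(O[Si](C)(C)C(C)(C)C)c2)nc1C)c1cc(OC)c(O[Si](C)(C)C(C)(C)C)c(OC)c1
F4 | step 5 | silicon-bridged 7-oxa-2-azanorbornadiene adduct | COC(=O)C1=C2[C@@H](c3cc(OC)c(O[Si](C)(C)C(C)(C)C)c(OC)c3)O[Si](C(C)C)(C(C)C)C23OC1(c1ccc(O[Si](C)(C)C(C)(C)C)c(O[Si](C)(C)C(C)(C)C)c1)N=C3C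
F5 | step 5 | oxasilole-fused furan-3-carboxylate | COC(=O)c1c2[C@@H](c3cc(OC)c(O[Si](C)(C)C(C)(C)C)c(OC)c3)O[Si](C(C)C)(C(C)C)c2oc1-c1ccc(O[Si](C)(C)C(C)(C)C)c(O[Si](C)(C)C(C)(C)C)c1
F6 | step 5 | (3R)-6-(3,4-dihydroxyphenyl)-3-(4-hydroxy-3,5-dimethoxyphenyl)-1H,3H-furo[3,4-c]furan-1-one | COc1cc([C@H]2OC(=O)c3c2coc3-c2ccc(O)c(O)c2)cc(OC)c1O
F7 | step 6 | (3S,3aS)-6-[3,4-bis(tert-butyldimethylsilyloxy)phenyl]-3-[4-(tert-butyldimethylsilyloxy)-3,5-dimethoxyphenyl]-3a,4-dihydro-1H,3H-furo[3,4-c]furan-1-one | COc1cc([C@H]2OC(=O)C3=C(c4ccc(O[Si](C)(C)C(C)(C)C)c(O[Si](C)(C)C(C)(C)C)c4)OC[C@H]32)cc(OC)c1O[Si](C)(C)C(C)(C)C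
F0 | step 4 | none | none
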